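**Retrosynthetic overview**

- Feature: in each benzene ring the two bromines sit on neighbouring C2 and C3, C1 bears the bridging methylene C7, C4 and C5 bear oxygen, and C6 bears hydrogen. C1–C6–C5–C4 therefore maps atom for atom onto C6–C5–C4–C3 of a 6-alkyl-3,4-dialkoxy-2-pyrone, and C2–C3 onto a symmetrical alkyne.
- Endgame: the four O–H come from O–Me (BBr3) and the four C–Br from C–SiMe3 (ipso-bromodesilylation). This leads back to bis[4,5-dimethoxy-2,3-bis(trimethylsilyl)phenyl]methane.
- Key disconnection: C1–C2 and C3–C4 of both benzene rings, back to bis(3,4-dimethoxy-2-oxo-2H-pyran-6-yl)methane and two bis(trimethylsilyl)acetylene, the two lactone CO2 units being lost in the forward step (twofold pyrone Diels–Alder/decarboxylation).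
- Bis-pyrone: it comes from 6,6'-methylenebis(4-hydroxy-2-pyrone) by C3-methoxylation (diazo transfer, then O–H insertion) and O4-methylation. That compound is cut at both O1–C2 bonds (ketene lactonisation) and both C5–C6 bonds (γ-acylation) into malonyl dichloride, which supplies C6–C7–C6', and two units of 2,2,6-trimethyl-1,3-dioxin-4-one. This acetal-locked acetoacetate replaces the open dianion so that the chain can neither lactonise the wrong way round nor aromatise.
- Ring order: both 2-pyrone rings form together (step 2), then both benzene rings (step 6), each pyrone ring being consumed as its benzene ring forms.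

Key step: step 6

Remark: ring atoms are numbered C1–C6 with C1 on the methylene C7. The target has no stereocentre; the only stereocentres of the route are the transient bridgeheads of the Diels–Alder adducts. The bis-diazo compound of step 3 is energetic and is to be made in small batches and used at once.

**Step 1**
Reactants: 1 2,2,6-trimethyl-4H-1,3-dioxin-4-one; 2 malonyl dichloride
Product: 4 1,5-bis(2,2-dimethyl-4-oxo-4H-1,3-dioxin-6-yl)pentane-2,4-dione, via lithium dienolate 3 (not isolated)
Conditions: 1 (5 equiv), LiN(SiMe3)2 (5 equiv), THF, −78 °C; 2 (1 equiv) in THF added slowly, −78 °C; AcOH quench at −78 °C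
Reagents that add atoms: lithium bis(trimethylsilyl)amide, [Li+].C[Si](C)(C)[N-][Si](C)(C)C (lithium of 3 only)
Why: Vinylogous (γ-selective) Claisen-type C-acylation of a dioxinone lithium dienolate by an acid chloride is established, malonyl half-ester chlorides included; the excess of 3 takes up the acidic protons, a ketene formed from 2 by proton loss is captured by 3 at the same carbonyl carbon, and the ring oxygen locked in the acetal cannot close onto the second COCl as an open acetoacetate enolate oxygen would.

**Step 2**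
Reactants: 4 1,5-bis(2,2-dimethyl-4-oxo-4H-1,3-dioxin-6-yl)pentane-2,4-dione
Product: 8 6,6'-methylenebis(4-hydroxy-2H-pyran-2-one), via acylketene 5 (not isolated), via pyrone dioxinone 6 (not isolated), via pyronyl acylketene 7 (not isolated)
Conditions: PhMe (0.02 M), reflux
Reagents that add atoms: none
Why: Thermal retro-[4+2] loss of acetone from each dioxinone gives an acylketene whose ketene carbon is captured by the enol oxygen of the ketone four carbons away (six-membered lactonisation), the standard thermolysis of 6-(2-oxoalkyl)dioxinones to 6-substituted 4-hydroxy-2-pyrones, and the neutral medium avoids base-induced aldol aromatisation of the polycarbonyl chain.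

**Step 3**
Reactants: 8 6,6'-methylenebis(4-hydroxy-2H-pyran-2-one)
Product: 9 6,6'-methylenebis(3-diazo-2H-pyran-2,4(3H)-dione)
Conditions: 4-AcNHC6H4SO2N3 (2.05 equiv), Et3N (2.2 equiv), MeCN, 0 °C → rt
Reagents that add atoms: 4-acetamidobenzenesulfonyl azide, CC(=O)Nc1ccc(cc1)S(=O)(=O)N=[N+]=[N-]
Why: Regitz diazo transfer: the triethylammonium enolate of each 4-hydroxy-2-pyrone (a cyclic β-keto lactone, far more acidic than C7–H2) attacks the terminal nitrogen of the sulfonyl azide through C3 and collapses to the 2-diazo-1,3-dicarbonyl unit, the near-stoichiometric azide leaving the methylene bridge untouched.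

**Step 4**
Reactants: 9 6,6'-methylenebis(3-diazo-2H-pyran-2,4(3H)-dione)
Product: 10 6,6'-methylenebis(4-hydroxy-3-methoxy-2H-pyran-2-one)
Conditions: Rh2(OAc)4 (2 mol %), MeOH (large excess), ClCH2CH2Cl, 70 °C, slow addition of 9
Reagents that add atoms: methanol, CO
Why: Rh2(OAc)4-catalysed O–H insertion of a cyclic 2-diazo-1,3-dicarbonyl compound into an alcohol: loss of N2, attack of methanol on the electrophilic carbene carbon and a proton shift place OMe on C3, enolisation restores the 4-hydroxy-2-pyrone, and the excess of methanol outruns Wolff ring contraction and insertion into the product O–H.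

**Step 5**
Reactants: 10 6,6'-methylenebis(4-hydroxy-3-methoxy-2H-pyran-2-one)
Product: 11 bis(3,4-dimethoxy-2-oxo-2H-pyran-6-yl)methane
Conditions: MeOH (2.6 equiv), PPh3 (2.5 equiv), DIAD (2.5 equiv), THF, 0 °C → rt
Reagents that add atoms: methanol, CO
Why: Mitsunobu O-alkylation of 4-hydroxy-2-pyrones, known to give the 4-alkoxy-2-pyrone and not the 2-alkoxy-4-pyranone, methylates only the acidic enols under neutral conditions, whereas a carbonate base plus a methylating agent could also C-methylate the doubly activated methylene C7.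

**Step 6**
Reactants: 11 bis(3,4-dimethoxy-2-oxo-2H-pyran-6-yl)methane; 12 bis(trimethylsilyl)acetylene
Product: 16 bis[4,5-dimethoxy-2,3-bis(trimethylsilyl)phenyl]methane, via bridged lactone 13 (not isolated), via aryl pyrone 14 (not isolated), via second bridged lactone 15 (not isolated)
Conditions: 12 (30 equiv), minimum 1,2-dichlorobenzene to dissolve 11, BHT (5 mol %), closed base-washed and silylated pressure vessel, 200 °C
Reagents that add atoms: none
Why: Each 2-pyrone serves as the 4π partner through C3=C4–C5=C6 and takes up the alkyne 12 across C3 and C6 in a concerted thermal [4+2] cycloaddition, giving the 2-oxabicyclo[2.2.2]octa-5,7-dien-3-one 13 (later 15), which loses CO2 in a retro-[4+2] step, so every productive encounter is irreversible. The closest known reaction type is the thermal Diels–Alder/decarboxylation of 2-pyrones (the parent, 5-bromo-2-pyrone, methyl coumalate) with bis(trimethylsilyl)acetylene to 1,2-bis(trimethylsilyl)benzenes. Both benzene rings close in the same intermolecular mode, C1–C2 from pyrone C6 and C3–C4 from pyrone C3, and aromatise by extrusion, ring A first (14) and ring B after it. No stereocentre survives, since the bridgeheads of 13 and 15 arise as racemates and become sp2 carbons on loss of CO2. There is no regiochemical question because both ends of 12 are alike, and chemoselectivity rests on the pyrone dienes being the only 4π units, with C5–H and the methylene C7 as spectators. What the step needs is rate, since a donor-substituted diene substituted at both termini meets a bulky unactivated alkyne; a large excess of 12 at about 200 °C is meant to supply it, and the acid-free vessel is meant to prevent protodesilylation or silyl shift in the crowded product.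

**Step 7**
Reactants: 16 bis[4,5-dimethoxy-2,3-bis(trimethylsilyl)phenyl]methane
Product: 17 bis(2,3-dibromo-4,5-dimethoxyphenyl)methane
Conditions: Br2 (4.2 equiv), CH2Cl2, −78 → 0 °C, dark; aq Na2S2O3
Reagents that add atoms: bromine, BrBr
Why: Ipso-bromodesilylation (electrophilic aromatic substitution at the silicon-bearing carbon): β-silicon stabilisation of the arenium ion and relief of strain between the vicinal SiMe3 groups make attack at C2 (para to the C5 methoxy) and C3 (ortho to the C4 methoxy) faster than attack at C6–H, and near-stoichiometric bromine in the cold and dark spares C6–H and the benzylic C7–H.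

**Step 8**
Reactants: 17 bis(2,3-dibromo-4,5-dimethoxyphenyl)methane
Product: 18 bis(2,3-dibromo-4,5-dihydroxyphenyl)methane (target)
Conditions: BBr3 (8 equiv), CH2Cl2, −78 °C → rt; then H2O, 0 °C
Reagents that add atoms: none
Why: Lewis acid cleavage of aryl methyl ethers: BBr3 binds each methoxy oxygen, bromide removes the methyl group by SN2 attack, the aryl bromides and the diarylmethane are inert, and hydrolysis of the aryl borates frees both catechols.

**Compound list**

1 | 2,2,6-trimethyl-4H-1,3-dioxin-4-one | CC1=CC(=O)OC(C)(C)O1 | starting material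
2 | malonyl dichloride | O=C(Cl)CC(Cl)=O | starting material
3 | lithium 2,2-dimethyl-6-methylidene-6H-1,3-dioxin-4-olate (lithium dienolate of 1) | [Li+].[O-]C1=CC(=C)OC(C)(C)O1 | intermediate (not isolated)
4 | 1,5-bis(2,2-dimethyl-4-oxo-4H-1,3-dioxin-6-yl)pentane-2,4-dione | CC1(C)OC(CC(=O)CC(=O)CC2=CC(=O)OC(C)(C)O2)=CC(=O)O1 | intermediate
5 | 8-(2,2-dimethyl-4-oxo-4H-1,3-dioxin-6-yl)oct-1-ene-1,3,5,7-tetraone | CC1(C)OC(CC(=O)CC(=O)CC(=O)C=C=O)=CC(=O)O1 | intermediate (not isolated)
6 | 6-[3-(4-hydroxy-2-oxo-2H-pyran-6-yl)-2-oxopropyl]-2,2-dimethyl-4H-1,3-dioxin-4-one | CC1(C)OC(CC(=O)CC2=CC(O)=CC(=O)O2)=CC(=O)O1 | intermediate (not isolated)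
7 | 6-(4-hydroxy-2-oxo-2H-pyran-6-yl)hex-1-ene-1,3,5-trione | O=C=CC(=O)CC(=O)CC1=CC(O)=CC(=O)O1 | intermediate (not isolated)
8 | 6,6'-methylenebis(4-hydroxy-2H-pyran-2-one) | O=C1C=C(O)C=C(CC2=CC(O)=CC(=O)O2)O1 | intermediate
9 | 6,6'-methylenebis(3-diazo-2H-pyran-2,4(3H)-dione) | [N-]=[N+]=C1C(=O)C=C(CC2=CC(=O)C(=[N+]=[N-])C(=O)O2)OC1=O | intermediate
10 | 6,6'-methylenebis(4-hydroxy-3-methoxy-2H-pyran-2-one) | COC1=C(O)C=C(CC2=CC(O)=C(OC)C(=O)O2)OC1=O | intermediate
11 | bis(3,4-dimethoxy-2-oxo-2H-pyran-6-yl)methane | O=C1OC(CC2=CC(OC)=C(OC)C(=O)O2)=CC(OC)=C1OC | intermediate (key-step precursor)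
12 | bis(trimethylsilyl)acetylene | C[Si](C)(C)C#C[Si](C)(C)C | starting material
13 | 1-[(3,4-dimethoxy-2-oxo-2H-pyran-6-yl)methyl]-4,5-dimethoxy-7,8-bis(trimethylsilyl)-2-oxabicyclo[2.2.2]octa-5,7-dien-3-one (racemate, one enantiomer drawn) | CO[C@@]12C(=O)O[C@@](CC3=CC(OC)=C(OC)C(=O)O3)(C=C1OC)C(=C2[Si](C)(C)C)[Si](C)(C)C | intermediate (not isolated)
14 | 6-{[4,5-dimethoxy-2,3-bis(trimethylsilyl)phenyl]methyl}-3,4-dimethoxy-2H-pyran-2-one | COc1cc(CC2=CC(OC)=C(OC)C(=O)O2)c([Si](C)(C)C)c([Si](C)(C)C)c1OC | intermediate (not isolated)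
15 | 1-{[4,5-dimethoxy-2,3-bis(trimethylsilyl)phenyl]methyl}-4,5-dimethoxy-7,8-bis(trimethylsilyl)-2-oxabicyclo[2.2.2]octa-5,7-dien-3-one (racemate, one enantiomer drawn) | CO[C@@]12C(=O)O[C@@](Cc3cc(OC)c(OC)c([Si](C)(C)C)c3[Si](C)(C)C)(C=C1OC)C(=C2[Si](C)(C)C)[Si](C)(C)C | intermediate (not isolated)
16 | bis[4,5-dimethoxy-2,3-bis(trimethylsilyl)phenyl]methane | COc1cc(Cc2cc(OC)c(OC)c([Si](C)(C)C)c2[Si](C)(C)C)c([Si](C)(C)C)c([Si](C)(C)C)c1OC | intermediate (key-step product)
17 | bis(2,3-dibromo-4,5-dimethoxyphenyl)methane | COc1cc(Cc2cc(OC)c(OC)c(Br)c2Br)c(Br)c(Br)c1OC | intermediate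
18 | bis(2,3-dibromo-4,5-dihydroxyphenyl)methane | Oc1cc(Cc2cc(O)c(O)c(Br)c2Br)c(Br)c(Br)c1O | target

Total step count: 8. Longest linear sequence: 8 steps (1 or 2 to 18).

**Steps most likely to fail**

**Step 6.**
- Risk: the cycloaddition may be too slow to compete with thermal breakdown of the bis-pyrone. The diene is donor-substituted and carries a substituent at both reacting termini, while the alkyne is bulky and unactivated. The crowded vicinal silyl groups may also be lost or shifted by traces of acid at 200 °C.
- Fallback: keep the same ring construction but change the dienophile to one that matches the electron-rich diene.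
- Setting out from 11, heating with dimethyl acetylenedicarboxylate (xylene, 140 °C; normal-electron-demand pyrone Diels–Alder with loss of CO2) should give tetramethyl 6,6'-methylenebis(3,4-dimethoxybenzene-1,2-dicarboxylate) F1.
- Saponification (KOH, aqueous ethylene glycol, 120 °C) gives 6,6'-methylenebis(3,4-dimethoxybenzene-1,2-dicarboxylic acid) F2.
- Fourfold ipso-bromodecarboxylation of the electron-rich carboxylates (Bu4NBr3, K3PO4, MeCN, 100 °C), each carboxyl group lying ortho or para to a methoxy group, comes back to the route at 17.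

**Step 1.**
- Risk: proton transfer from the acidic CH2 of the diacid chloride to the dienolate, oligomerisation of the derived ketenes, O-acylation, arrest after a single acylation, and base-induced aldol aromatisation of the product before the quench may all erode the double acylation.
- Fallback: make the central carbon the nucleophile instead of the electrophile, so that no diacid chloride meets a strong base.
- Setting out from 1, its dienolate 3 is acylated with allyl malonyl chloride (one acid chloride function only) to allyl 4-(2,2-dimethyl-4-oxo-4H-1,3-dioxin-6-yl)-3-oxobutanoate F3.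
- A second portion of 3 is carboxylated with CO2 to (2,2-dimethyl-4-oxo-4H-1,3-dioxin-6-yl)acetic acid F4, which oxalyl chloride converts into (2,2-dimethyl-4-oxo-4H-1,3-dioxin-6-yl)acetyl chloride F5.
- Soft enolisation of F3 (MgCl2, pyridine, CH2Cl2, 0 °C) and C-acylation with F5 at the carbon between ketone and ester gives allyl 4-(2,2-dimethyl-4-oxo-4H-1,3-dioxin-6-yl)-2-[(2,2-dimethyl-4-oxo-4H-1,3-dioxin-6-yl)acetyl]-3-oxobutanoate F6.
- Tsuji–Trost deallylation with decarboxylation (Pd(PPh3)4, morpholine, THF, 0 °C) removes the ester and comes back to the route at 4.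

**Step 7.**
- Risk: once C2 carries bromine, displacement of the second silyl group at C3 slows down. C–H bromination at C6 (ortho to the coplanar C5 methoxy group) or radical bromination at C7 may then compete, and four clean substitutions are needed in one molecule.
- Fallback: make the rings less nucleophilic before bromine is introduced, by carrying acetates instead of methyl ethers.
- Setting out from 9, Rh2(OAc)4-catalysed O–H insertion into acetic acid gives bis(3-acetoxy-4-hydroxy-2-oxo-2H-pyran-6-yl)methane F7.
- Acetylation (Ac2O, pyridine) gives bis(3,4-diacetoxy-2-oxo-2H-pyran-6-yl)methane F8.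
- Cycloaddition with 12 as in step 6 gives bis[4,5-diacetoxy-2,3-bis(trimethylsilyl)phenyl]methane F9. The acyloxy groups bring the diene closer to the electron-poor pyrones known to accept 12.
- Br2 then meets rings on which only the silicon-bearing positions should react and gives bis(4,5-diacetoxy-2,3-dibromophenyl)methane F10.
- Acid methanolysis (HCl, MeOH, rt) comes back to the route at 18, and step 8 is dropped.

**Further compounds**

F1 | step 6 | tetramethyl 6,6'-methylenebis(3,4-dimethoxybenzene-1,2-dicarboxylate) | COc1cc(Cc2cc(OC)c(OC)c(C(=O)OC)c2C(=O)OC)c(C(=O)OC)c(C(=O)OC)c1OC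
F2 | step 6 | 6,6'-methylenebis(3,4-dimethoxybenzene-1,2-dicarboxylic acid) | COc1cc(Cc2cc(OC)c(OC)c(C(O)=O)c2C(O)=O)c(C(O)=O)c(C(O)=O)c1OC
F3 | step 1 | allyl 4-(2,2-dimethyl-4-oxo-4H-1,3-dioxin-6-yl)-3-oxobutanoate | C=CCOC(=O)CC(=O)CC1=CC(=O)OC(C)(C)O1
F4 | step 1 | (2,2-dimethyl-4-oxo-4H-1,3-dioxin-6-yl)acetic acid | OC(=O)CC1=CC(=O)OC(C)(C)O1
F5 | step 1 | (2,2-dimethyl-4-oxo-4H-1,3-dioxin-6-yl)acetyl chloride | ClC(=O)CC1=CC(=O)OC(C)(C)O1
F6 | step 1 | allyl 4-(2,2-dimethyl-4-oxo-4H-1,3-dioxin-6-yl)-2-[(2,2-dimethyl-4-oxo-4H-1,3-dioxin-6-yl)acetyl]-3-oxobutanoate | C=CCOC(=O)C(C(=O)CC1=CC(=O)OC(C)(C)O1)C(=O)CC1=CC(=O)OC(C)(C)O1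
F7 | step 7 | bis(3-acetoxy-4-hydroxy-2-oxo-2H-pyran-6-yl)methane | CC(=O)OC1=C(O)C=C(CC2=CC(O)=C(OC(C)=O)C(=O)O2)OC1=O
F8 | step 7 | bis(3,4-diacetoxy-2-oxo-2H-pyran-6-yl)methane | CC(=O)OC1=C(OC(C)=O)C=C(CC2=CC(OC(C)=O)=C(OC(C)=O)C(=O)O2)OC1=O
F9 | step 7 | bis[4,5-diacetoxy-2,3-bis(trimethylsilyl)phenyl]methane | CC(=O)Oc1cc(Cc2cc(OC(C)=O)c(OC(C)=O)c([Si](C)(C)C)c2[Si](C)(C)C)c([Si](C)(C)C)c([Si](C)(C)C)c1OC(C)=O
F10 | step 7 | bis(4,5-diacetoxy-2,3-dibromophenyl)methane | CC(=O)Oc1cc(Cc2cc(OC(C)=O)c(OC(C)=O)c(Br)c2Br)c(Br)c(Br)c1OC(C)=O
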